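**Retrosynthetic overview**

- The last bond made is the one between the CH2 linker and the trione ring carbon. It comes from a Knoevenagel condensation with transfer hydrogenation between a cyclopentanecarbaldehyde and the only C–H carbon of an acyl trione.
- The strategy rests on this feature: the five cyclopentane carbons, the ring methyl, the isopropenyl group and the CH2 linker are the ten carbons of limonene with its ring alkene cut, and the ring bond between the C(OH)CH3 carbon and the linker-bearing CH is an aldol bond.
- The cyclopentane is therefore closed by an amine-catalysed intramolecular aldol reaction of the keto-aldehyde from (S)-limonene. The limonene stereocentre steers both new centres under equilibrating conditions.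
- The six-membered ring is bought as 2-methylphloroglucinol, acylated with the (R)-2-methylbutanoyl group and dearomatised by C-prenylation at the methyl-bearing carbon. The quaternary-carbon epimers are separated.
- Ring order: the cyclopentane is the only ring closed (step 3); the six-membered ring is carried in as an arene and dearomatised (step 5).

Key step: step 3

Assumption: the acyl trione unit is a tautomer mixture and is drawn throughout in the enol form of the given SMILES; (R)-2-methylbutanoic acid is taken as a commercial material of high enantiomeric purity.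

**Route**

Step 1
Reactants: 1 (S)-(−)-limonene
Product: 2 (4S)-limonene 1,2-oxide, mixture of cis and trans epoxides
Conditions: mCPBA (1.0 equiv), CH2Cl2, 0 °C
Reagents that add atoms: mCPBA, O=C(OO)c1cccc(Cl)c1
Why: Prilezhaev epoxidation, in which the electrophilic peracid reacts at the more electron-rich trisubstituted ring alkene and leaves the 1,1-disubstituted isopropenyl alkene; the epoxide carbons need no control because both become carbonyl carbons in step 2.

Step 2
Reactants: 2 (4S)-limonene 1,2-oxide
Product: 4 (3S)-6-oxo-3-(prop-1-en-2-yl)heptanal, via limonene-1,2-diol 3 (not isolated)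
Conditions: H5IO6 (1.2 equiv), THF/H2O, 0 °C to rt
Reagents that add atoms: water, O
Why: Acid-catalysed anti hydration of the epoxide gives the trans diol, which periodic acid cleaves at once (Malaprade glycol cleavage) to the methyl ketone and the aldehyde, while the isopropenyl alkene and the limonene stereocentre (C3 of 4) are not touched.

Step 3
Reactants: 4 (3S)-6-oxo-3-(prop-1-en-2-yl)heptanal
Product: 5 (1R,2S,5S)-2-hydroxy-2-methyl-5-(prop-1-en-2-yl)cyclopentane-1-carbaldehyde
Conditions: pyrrolidine (20 mol%), AcOH (20 mol%), THF/H2O (20:1), 0.05 M, 0 °C to rt; pH 7 buffer quench once the isomer composition is steady and before enal builds up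
Reagents that add atoms: none
Why: Pyrrolidine condenses with the aldehyde of 4 to an enamine whose α-carbon (C2 of the heptanal) adds to the C6 ketone, and hydrolysis of the resulting iminium ion releases 5 and the amine; this is the amine-catalysed intramolecular enolexo aldol reaction of a keto-aldehyde, and the same substrate is known to go on to the cyclopentene carbaldehyde when heated with an amine salt. The cyclopentane closes in a 5-(enolexo)-exo-trig mode, forming the ring bond between the formyl-bearing CH and the methyl carbinol carbon. Both new centres are reversible under the conditions, C1 through enamine/iminium exchange and C2 through retro-aldol opening and re-closure, so the one fixed centre, the isopropenyl-bearing carbon from limonene, decides the outcome: the formyl group should settle trans to isopropenyl, and at C2 the small hydroxyl should take the position cis to formyl, where it can hydrogen-bond to the carbonyl, leaving the methyl trans. The step needs donor/acceptor chemoselectivity, which the faster enamine formation of a secondary amine with the aldehyde secures (hydroxide would enolise the ketone instead), and it must stop before loss of water, for which low temperature, a weak acid co-catalyst, added water and a neutral quench are chosen. The isopropenyl-bearing carbon is never α to a carbonyl group and cannot epimerise.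

Step 4
Reactants: 6 (R)-2-methylbutanoic acid; 7 2-methylphloroglucinol (2-methylbenzene-1,3,5-triol)
Product: 9 (2R)-2-methyl-1-(2,4,6-trihydroxy-3-methylphenyl)butan-1-one, via acid chloride 8 (not isolated)
Conditions: (COCl)2, DMF (cat.), CH2Cl2, 0 °C to rt; then 7, AlCl3 (3.5 equiv), CH2Cl2/PhNO2, 0 °C to rt; aq. HCl
Reagents that add atoms: none
Why: Acid chloride formation through the chloroiminium salt is followed by Friedel–Crafts acylation of the electron-rich arene, whose two open positions are equivalent so that one ketone forms and is deactivated towards a second acylation by chelation to aluminium; no stereocentre is formed, and the α-centre of the acyl group is kept by working at or below room temperature, its integrity to be checked by chiral HPLC.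

Step 5
Reactants: 9 (2R)-2-methyl-1-(2,4,6-trihydroxy-3-methylphenyl)butan-1-one; 10 prenyl bromide
Product: 11 (6R)-3,5-dihydroxy-6-methyl-6-(3-methylbut-2-en-1-yl)-2-[(2R)-2-methylbutanoyl]cyclohexa-2,4-dien-1-one
Conditions: NaOMe (2.2 equiv), MeOH, 0 °C; 10 (1.05 equiv), 0 °C to rt; aq. HCl; SiO2; preparative HPLC on amylose tris(3,5-dimethylphenylcarbamate)
Reagents that add atoms: none
Why: Alkylative dearomatisation, in which the phenoxide of 9 attacks prenyl bromide in an SN2 reaction through the methyl-bearing ring carbon (the most electron-rich carbon, as in the known geminal dialkylation of acylphloroglucinols in methanolic methoxide, where hydrogen bonding to the oxygens holds back O-alkylation); the quaternary centre forms without facial bias, so both C6 epimers should arise in about equal amounts, they are diastereomers because of the side-chain centre, the (6R) epimer 11 is obtained by the chromatographic separation, and its configuration has to be assigned (X-ray analysis of a derivative or measured against computed ECD) before it is taken on.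

Step 6
Reactants: 5 (1R,2S,5S)-2-hydroxy-2-methyl-5-(prop-1-en-2-yl)cyclopentane-1-carbaldehyde; 11 (6R)-acyl trione
Product: 13 target (6R)-3,5-dihydroxy-4-{[(1R,2S,5S)-2-hydroxy-2-methyl-5-(prop-1-en-2-yl)cyclopentyl]methyl}-6-methyl-6-(3-methylbut-2-en-1-yl)-2-[(2R)-2-methylbutanoyl]cyclohexa-2,4-dien-1-one, via alkylidene trione 12 (not isolated)
Conditions: L-proline (10 mol%), diethyl 2,6-dimethyl-1,4-dihydropyridine-3,5-dicarboxylate (Hantzsch ester, 1.2 equiv), CH2Cl2, rt; 5 added last
Reagents that add atoms: none
Why: Three-component reductive alkylation, in which amine-catalysed Knoevenagel condensation of the aldehyde with the only C–H carbon of the trione ring gives the electrophilic alkylidene trione 12, and this takes up hydride from the Hantzsch ester in a conjugate transfer hydrogenation faster than it can tautomerise or add a second trione; the new carbon is a CH2 group, so no stereocentre is formed and the five existing ones are carried through.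

**Compound list**

1 | (S)-(−)-limonene | C=C(C)[C@H]1CCC(C)=CC1 | starting material
2 | (4S)-limonene 1,2-oxide, (4S)-1-methyl-4-(prop-1-en-2-yl)-7-oxabicyclo[4.1.0]heptane, cis/trans mixture at the epoxide | C=C(C)[C@H]1CCC2(C)OC2C1 | intermediate
3 | (1R,2R,4S)-1-methyl-4-(prop-1-en-2-yl)cyclohexane-1,2-diol (trans diol; any other diol isomer is cleaved to the same product) | C=C(C)[C@H]1CC[C@@](C)(O)[C@H](O)C1 | intermediate (not isolated)
4 | (3S)-6-oxo-3-(prop-1-en-2-yl)heptanal | C=C(C)[C@@H](CCC(C)=O)CC=O | intermediate (key-step precursor)
5 | (1R,2S,5S)-2-hydroxy-2-methyl-5-(prop-1-en-2-yl)cyclopentane-1-carbaldehyde | C=C(C)[C@H]1CC[C@](C)(O)[C@@H]1C=O | intermediate (key-step product)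
6 | (R)-2-methylbutanoic acid | CC[C@@H](C)C(=O)O | starting material
7 | 2-methylphloroglucinol | Cc1c(O)cc(O)cc1O | starting material
8 | (R)-2-methylbutanoyl chloride | CC[C@@H](C)C(=O)Cl | intermediate (not isolated)
9 | (2R)-2-methyl-1-(2,4,6-trihydroxy-3-methylphenyl)butan-1-one | CC[C@@H](C)C(=O)c1c(O)cc(O)c(C)c1O | intermediate
10 | prenyl bromide (1-bromo-3-methylbut-2-ene) | CC(C)=CCBr | starting material
11 | (6R)-3,5-dihydroxy-6-methyl-6-(3-methylbut-2-en-1-yl)-2-[(2R)-2-methylbutanoyl]cyclohexa-2,4-dien-1-one | CC[C@@H](C)C(=O)C1=C(O)C=C(O)[C@@](C)(CC=C(C)C)C1=O | intermediate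
12 | alkylidene trione from 5 and 11 (exocyclic C=CH, alkene geometry not defined) | C=C(C)[C@H]1CC[C@](C)(O)[C@@H]1C=C2C(O)=C(C(=O)[C@H](C)CC)C(=O)[C@](C)(CC=C(C)C)C2=O | intermediate (not isolated)
13 | CNP0299585.1, (6R)-3,5-dihydroxy-4-{[(1R,2S,5S)-2-hydroxy-2-methyl-5-(prop-1-en-2-yl)cyclopentyl]methyl}-6-methyl-6-(3-methylbut-2-en-1-yl)-2-[(2R)-2-methylbutanoyl]cyclohexa-2,4-dien-1-one | C=C(C)[C@H]1CC[C@](C)(O)[C@@H]1CC1=C(O)[C@@](C)(CC=C(C)C)C(=O)C(C(=O)[C@H](C)CC)=C1O | target

**Step count**

Total: 6 steps. Longest linear sequence: 4 steps (steps 1, 2, 3, 6); the trione branch is steps 4 and 5.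

**Steps most likely to fail**

Step 3. Loss of water from the catalyst-bound aldol may outrun its hydrolysis, so that material drains to the conjugated enal, or the equilibration of the two new centres may stall at a mixture of ring diastereomers. The fallback sets out from 4 and comes back at 5.
- The dehydration is driven to completion (piperidine, AcOH, benzene, reflux, water separator) to give the enal (5R)-2-methyl-5-(prop-1-en-2-yl)cyclopent-1-ene-1-carbaldehyde F1.
- Weitz–Scheffer epoxidation (H2O2, NaOH, MeOH, 0 °C) leaves the isopropenyl group alone and should place the oxygen on the face away from the neighbouring isopropenyl group, giving the epoxy aldehyde (1R,2R,5S)-5-methyl-2-(prop-1-en-2-yl)-6-oxabicyclo[3.1.0]hexane-1-carbaldehyde F2.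
- An N-heterocyclic-carbene redox esterification (3-benzyl-4,5-dimethylthiazolium chloride, iPr2NEt, MeOH/CH2Cl2, rt) opens the epoxide at the α-carbon and gives methyl (1R,2S,5S)-2-hydroxy-2-methyl-5-(prop-1-en-2-yl)cyclopentane-1-carboxylate F3, with the tertiary alcohol fixed by the epoxide face.
- LiAlH4 (THF, 0 °C) reduces the ester to (1S,2S,3S)-2-(hydroxymethyl)-1-methyl-3-(prop-1-en-2-yl)cyclopentan-1-ol F4, and TEMPO/PhI(OAc)2 (CH2Cl2, rt) oxidises only the primary alcohol to 5.
- The protonation that follows epoxide opening is expected from the less hindered face and may give the ring CH centre partly or mainly in the wrong sense. The formyl group is then brought trans to isopropenyl at the aldehyde stage with a catalytic tertiary amine (DBU, CH2Cl2, 0 °C), which enolises the aldehyde without opening the secondary-amine dehydration channel.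

Step 6. The β-hydroxy aldehyde may open by retro-aldol reaction or lose water in the amine/acid medium before it condenses with the trione. The fallback sets out from 5 and comes back at 13.
- The tertiary alcohol is capped (TESOTf, 2,6-lutidine, CH2Cl2, −78 °C) to give (1R,2S,5S)-2-methyl-5-(prop-1-en-2-yl)-2-(triethylsilyloxy)cyclopentane-1-carbaldehyde F5.
- The reductive alkylation with 11 is run as in step 6 and should pass through the silylated alkylidene trione F6 to the O-triethylsilyl ether of 13 F7.
- HF·pyridine (THF, 0 °C) removes the silyl group and gives 13.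

Step 5. Alkylation may drift to oxygen, to the unsubstituted ring carbon and to double alkylation instead of the methyl-bearing carbon. The fallback reverses the order of the two alkyl groups; it sets out from 6 (converted into 8 as in step 4) and comes back at 11.
- Phloroglucinol is acylated with 8 (AlCl3, CH2Cl2/PhNO2, 0 °C to rt) to (2R)-2-methyl-1-(2,4,6-trihydroxyphenyl)butan-1-one F8.
- C-prenylation with 10 (NaOMe, MeOH, 0 °C) gives the aromatic mono-prenyl compound (2R)-2-methyl-1-[2,4,6-trihydroxy-3-(3-methylbut-2-en-1-yl)phenyl]butan-1-one F9.
- The small electrophile MeI (NaOMe, MeOH, 0 °C to rt) then alkylates the prenyl-bearing carbon, as in the known geminal methylation of acylphloroglucinols, and the same separation of C6 epimers delivers 11.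

**Further compounds**

F1 | step 3 | (5R)-2-methyl-5-(prop-1-en-2-yl)cyclopent-1-ene-1-carbaldehyde | C=C(C)[C@H]1CCC(C)=C1C=O
F2 | step 3 | (1R,2R,5S)-5-methyl-2-(prop-1-en-2-yl)-6-oxabicyclo[3.1.0]hexane-1-carbaldehyde | C=C(C)[C@H]1CC[C@]2(C)O[C@]12C=O
F3 | step 3 | methyl (1R,2S,5S)-2-hydroxy-2-methyl-5-(prop-1-en-2-yl)cyclopentane-1-carboxylate | C=C(C)[C@H]1CC[C@](C)(O)[C@@H]1C(=O)OC
F4 | step 3 | (1S,2S,3S)-2-(hydroxymethyl)-1-methyl-3-(prop-1-en-2-yl)cyclopentan-1-ol | C=C(C)[C@H]1CC[C@](C)(O)[C@@H]1CO
F5 | step 6 | (1R,2S,5S)-2-methyl-5-(prop-1-en-2-yl)-2-(triethylsilyloxy)cyclopentane-1-carbaldehyde | C=C(C)[C@H]1CC[C@](C)(O[Si](CC)(CC)CC)[C@@H]1C=O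
F6 | step 6 | silylated alkylidene trione from F5 and 11 (alkene geometry not defined) | C=C(C)[C@H]1CC[C@](C)(O[Si](CC)(CC)CC)[C@@H]1C=C2C(O)=C(C(=O)[C@H](C)CC)C(=O)[C@](C)(CC=C(C)C)C2=O
F7 | step 6 | O-triethylsilyl ether of 13 | C=C(C)[C@H]1CC[C@](C)(O[Si](CC)(CC)CC)[C@@H]1CC1=C(O)[C@@](C)(CC=C(C)C)C(=O)C(C(=O)[C@H](C)CC)=C1O
F8 | step 5 | (2R)-2-methyl-1-(2,4,6-trihydroxyphenyl)butan-1-one | CC[C@@H](C)C(=O)c1c(O)cc(O)cc1O
F9 | step 5 | (2R)-2-methyl-1-[2,4,6-trihydroxy-3-(3-methylbut-2-en-1-yl)phenyl]butan-1-one | CC[C@@H](C)C(=O)c1c(O)cc(O)c(CC=C(C)C)c1O
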